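**Plan**

- Retrosynthesis first cuts the depside ester bond between the ring B carbonyl and O4 of ring A. Both halves then trace back to one resorcylate, benzyl 2,4-dihydroxy-6-[(2-pentyl-1,3-dioxolan-2-yl)methyl]benzoate.
- That ring is cut at C1–C2 and C5–C6. Ring A (and ring B likewise) has oxygen on C2 ortho and on C4 para to the C1 carboxyl, with the 2-oxoheptyl arm on C6. This is the pattern a 1,1,3-trioxygenated butadiene leaves on an alkynoate whose β-carbon holds the arm.
- The ynoate is cut at the alkyne–carboxyl bond and at the carbinol–CH2 bond, giving hexanal, 3-bromoprop-1-yne and benzyl chloroformate.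
- Forward: the chain is assembled and the ketone masked (steps 1–4), and the ring is closed by cycloaddition and aromatization (step 5). One portion is converted into the ring B acid (steps 6–7) and joined to the free C4 hydroxyl of a second portion (step 8). The ketals and then the benzyl groups are removed (steps 9–10).
- Stereochemistry: the target has no stereocentre. The racemic carbinol of step 1 is oxidized away, and the ketal carbon of the cycloadduct disappears on aromatization.

Key step: step 5

Assumption: diene 10 is used as purchased and freshly distilled (it is otherwise accessible from methyl acetoacetate by two silylations); its C1=C2 geometry is irrelevant because it is lost in the arene.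

**Route**

Step 1
Reactants: 1 hexanal; 2 3-bromoprop-1-yne
Product: 4 racemic non-1-yn-4-ol, via allenylzinc bromide 3 (not isolated)
Conditions: Zn dust, THF, 0 °C; then 1, −78 → 0 °C; 1 M HCl work-up
Reagents that add atoms: none
Why: Barbier-type propargylation in which the allenylzinc reagent adds to the aldehyde through a cyclic SE2' transition state and so should give the homopropargylic rather than the allenic alcohol; the new carbinol centre is racemic and is removed in step 2.

Step 2
Reactants: 4 non-1-yn-4-ol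
Product: 5 non-1-yn-4-one
Conditions: Dess–Martin periodinane (1.2 equiv), CH2Cl2, 0 °C → rt; used at once
Reagents that add atoms: none
Why: Dess–Martin oxidation of a secondary alcohol runs under neutral to weakly acidic conditions, which should avoid the base-triggered propargyl-to-allenyl shift of the β,γ-ynone.

Step 3
Reactants: 5 non-1-yn-4-one
Product: 6 2-pentyl-2-(prop-2-yn-1-yl)-1,3-dioxolane
Conditions: (TMSOCH2)2 (1.5 equiv), TMSOTf (5 mol %), CH2Cl2, −78 → −20 °C; pyridine quench
Reagents that add atoms: 1,2-bis(trimethylsilyloxy)ethane, C[Si](C)(C)OCCO[Si](C)(C)C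
Why: Lewis-acid-catalysed silyl-transfer ketalization forms the dioxolane at low temperature under aprotic conditions, driven by hexamethyldisiloxane formation, a reaction type known to protect β,γ-unsaturated ketones without migration of the unsaturation.

Step 4
Reactants: 6 2-pentyl-2-(prop-2-yn-1-yl)-1,3-dioxolane; 7 benzyl chloroformate
Product: 9 benzyl 4-(2-pentyl-1,3-dioxolan-2-yl)but-2-ynoate, via lithium acetylide 8 (not isolated)
Conditions: n-BuLi (1.05 equiv), THF, −78 °C; then cannulated into 7 (1.5 equiv), THF, −78 → 0 °C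
Reagents that add atoms: none
Why: Deprotonation of the terminal alkyne and C-acylation of the lithium acetylide by a chloroformate is a standard ynoate synthesis, and inverse addition should suppress a second acetylide addition to the product.

Step 5
Reactants: 9 benzyl 4-(2-pentyl-1,3-dioxolan-2-yl)but-2-ynoate; 10 1-methoxy-1,3-bis(trimethylsilyloxy)buta-1,3-diene
Product: 13 benzyl 2,4-dihydroxy-6-[(2-pentyl-1,3-dioxolan-2-yl)methyl]benzoate, via cyclohexa-1,4-diene cycloadduct 11 (not isolated), via 4-O-trimethylsilyl resorcylate 12 (not isolated)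
Conditions: 10 (3 equiv, in portions), xylene, 130 °C, sealed tube; then K2CO3 (cat.), MeOH, 0 °C
Reagents that add atoms: none
Why: A concerted but asynchronous normal-demand (4+2) cycloaddition joins the electron-rich diene 10 to the electron-poor ynoate 9; its closest known relatives are the resorcylate-forming Diels–Alder reactions of 1-alkoxy-1,3-bis(silyloxy)butadienes with acetylenic esters, in which a β-alkyl ynoate is a slow partner that needs heat and excess diene. Ring A closes in this single intermolecular event as the cyclohexa-1,4-diene 11, the ynoate α-carbon becoming C1, the ketene acetal carbon C2, the diene CH2 terminus C5 and the ynoate β-carbon C6, so that C1–C2 and C5–C6 are the two new ring bonds. The mixed silyl methyl ketal at C2 of 11 then expels methoxytrimethylsilane, the resulting dienone tautomerizes to the C2 phenol 12, and methanolysis removes the remaining silyl group from O4. The only stereocentre formed, the ketal carbon of 11, is erased on aromatization, so no stereocontrol is required. The step does need regiocontrol, and the diene supplies it: its unsubstituted CH2 terminus carries the largest HOMO coefficient and bonds to the ynoate β-carbon, while the ketene acetal carbon bonds to the α-carbon, which places one oxygen ortho and the other para to the ester. The product should emerge with the C2 hydroxyl hydrogen-bonded to the ester and the C4 hydroxyl free, the differentiation exploited in step 8.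

Step 6
Reactants: 13 benzyl 2,4-dihydroxy-6-[(2-pentyl-1,3-dioxolan-2-yl)methyl]benzoate
Product: 14 benzyl 2,4-bis(benzyloxy)-6-[(2-pentyl-1,3-dioxolan-2-yl)methyl]benzoate
Conditions: BnBr (2.5 equiv), K2CO3 (3 equiv), DMF, 60 °C
Reagents that add atoms: benzyl bromide, BrCc1ccccc1
Why: Williamson ether synthesis on both phenols, the hydrogen-bonded C2 hydroxyl being alkylated as well in warm DMF with excess carbonate, while the ketal and the ester are inert to these conditions.

Step 7
Reactants: 14 benzyl 2,4-bis(benzyloxy)-6-[(2-pentyl-1,3-dioxolan-2-yl)methyl]benzoate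
Product: 15 2,4-bis(benzyloxy)-6-[(2-pentyl-1,3-dioxolan-2-yl)methyl]benzoic acid
Conditions: KOH (10 equiv), DMSO/H2O (4:1), 90 °C; then 1 M HCl to pH 4 at 0 °C, rapid extraction
Reagents that add atoms: potassium hydroxide, [K+].[OH-]
Why: Saponification of a doubly ortho-substituted benzoate needs poorly solvated hydroxide in aqueous DMSO, conditions established for 2,4-dialkoxy-6-alkylbenzoates and harmless to the benzyl ethers and the base-stable ketal.

Step 8
Reactants: 15 2,4-bis(benzyloxy)-6-[(2-pentyl-1,3-dioxolan-2-yl)methyl]benzoic acid; 13 benzyl 2,4-dihydroxy-6-[(2-pentyl-1,3-dioxolan-2-yl)methyl]benzoate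
Product: 17 benzyl 4-({2,4-bis(benzyloxy)-6-[(2-pentyl-1,3-dioxolan-2-yl)methyl]benzoyl}oxy)-2-hydroxy-6-[(2-pentyl-1,3-dioxolan-2-yl)methyl]benzoate, via acid chloride 16 (not isolated)
Conditions: 1-chloro-N,N,2-trimethylprop-1-en-1-amine (1.1 equiv), CH2Cl2, 0 °C → rt; then 13 (1.0 equiv), Et3N (1.2 equiv), DMAP (10 mol %), CH2Cl2, 0 °C → rt
Reagents that add atoms: none
Why: The α-chloroenamine converts the acid into its chloride without releasing HCl, so the ketal should survive, and the DMAP-catalysed acylation of a phenol (the classical depside esterification) should go to the more acidic, unchelated C4 hydroxyl rather than the C2 hydroxyl held in a hydrogen bond to the ester.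

Step 9
Reactants: 17 benzyl 4-({2,4-bis(benzyloxy)-6-[(2-pentyl-1,3-dioxolan-2-yl)methyl]benzoyl}oxy)-2-hydroxy-6-[(2-pentyl-1,3-dioxolan-2-yl)methyl]benzoate
Product: 18 benzyl 4-{[2,4-bis(benzyloxy)-6-(2-oxoheptyl)benzoyl]oxy}-2-hydroxy-6-(2-oxoheptyl)benzoate
Conditions: 1 M aq. HCl/THF (1:3), rt
Reagents that add atoms: water, O
Why: Acid-catalysed hydrolysis frees both dialkyl ketones from their dioxolanes under conditions that the hindered aryl ester, the benzyl ester and the benzyl ethers tolerate, and base is avoided because an enolate next to the depside carbonyl could cleave it.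

Step 10
Reactants: 18 benzyl 4-{[2,4-bis(benzyloxy)-6-(2-oxoheptyl)benzoyl]oxy}-2-hydroxy-6-(2-oxoheptyl)benzoate
Product: 19 4-{[2,4-dihydroxy-6-(2-oxoheptyl)benzoyl]oxy}-2-hydroxy-6-(2-oxoheptyl)benzoic acid
Conditions: H2 (1 atm), 10% Pd/C, EtOAc, rt
Reagents that add atoms: none
Why: Catalytic hydrogenolysis removes the benzyl ester and both aryl benzyl ethers in one neutral operation that leaves aliphatic ketones and the depside ester untouched, so the sensitive keto acid should be obtained by filtration and evaporation alone.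

**Compound list**

1 | hexanal | CCCCCC=O | starting material
2 | 3-bromoprop-1-yne | C#CCBr | starting material
3 | allenylzinc bromide | C=C=C[Zn]Br | intermediate (not isolated)
4 | non-1-yn-4-ol (racemic) | CCCCCC(O)CC#C | intermediate
5 | non-1-yn-4-one | CCCCCC(=O)CC#C | intermediate
6 | 2-pentyl-2-(prop-2-yn-1-yl)-1,3-dioxolane | CCCCCC1(CC#C)OCCO1 | intermediate
7 | benzyl chloroformate | O=C(Cl)OCc1ccccc1 | starting material
8 | lithium 3-(2-pentyl-1,3-dioxolan-2-yl)prop-1-yn-1-ide | [Li]C#CCC1(CCCCC)OCCO1 | intermediate (not isolated)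
9 | benzyl 4-(2-pentyl-1,3-dioxolan-2-yl)but-2-ynoate | CCCCCC1(CC#CC(=O)OCc2ccccc2)OCCO1 | intermediate
10 | 1-methoxy-1,3-bis(trimethylsilyloxy)buta-1,3-diene (C1=C2 isomer mixture) | COC(=CC(=C)O[Si](C)(C)C)O[Si](C)(C)C | starting material
11 | benzyl 6-methoxy-2-[(2-pentyl-1,3-dioxolan-2-yl)methyl]-4,6-bis(trimethylsilyloxy)cyclohexa-1,4-diene-1-carboxylate (racemic) | COC1(O[Si](C)(C)C)C=C(O[Si](C)(C)C)CC(CC2(CCCCC)OCCO2)=C1C(=O)OCc1ccccc1 | intermediate (not isolated)
12 | benzyl 2-hydroxy-6-[(2-pentyl-1,3-dioxolan-2-yl)methyl]-4-(trimethylsilyloxy)benzoate | O=C(OCc1ccccc1)c1c(O)cc(O[Si](C)(C)C)cc1CC1(CCCCC)OCCO1 | intermediate (not isolated)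
13 | benzyl 2,4-dihydroxy-6-[(2-pentyl-1,3-dioxolan-2-yl)methyl]benzoate | O=C(OCc1ccccc1)c1c(O)cc(O)cc1CC1(CCCCC)OCCO1 | intermediate
14 | benzyl 2,4-bis(benzyloxy)-6-[(2-pentyl-1,3-dioxolan-2-yl)methyl]benzoate | O=C(OCc1ccccc1)c1c(OCc2ccccc2)cc(OCc2ccccc2)cc1CC1(CCCCC)OCCO1 | intermediate
15 | 2,4-bis(benzyloxy)-6-[(2-pentyl-1,3-dioxolan-2-yl)methyl]benzoic acid | O=C(O)c1c(OCc2ccccc2)cc(OCc2ccccc2)cc1CC1(CCCCC)OCCO1 | intermediate
16 | 2,4-bis(benzyloxy)-6-[(2-pentyl-1,3-dioxolan-2-yl)methyl]benzoyl chloride | O=C(Cl)c1c(OCc2ccccc2)cc(OCc2ccccc2)cc1CC1(CCCCC)OCCO1 | intermediate (not isolated)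
17 | benzyl 4-({2,4-bis(benzyloxy)-6-[(2-pentyl-1,3-dioxolan-2-yl)methyl]benzoyl}oxy)-2-hydroxy-6-[(2-pentyl-1,3-dioxolan-2-yl)methyl]benzoate | O=C(OCc1ccccc1)c1c(O)cc(OC(=O)c2c(OCc3ccccc3)cc(OCc3ccccc3)cc2CC2(CCCCC)OCCO2)cc1CC1(CCCCC)OCCO1 | intermediate
18 | benzyl 4-{[2,4-bis(benzyloxy)-6-(2-oxoheptyl)benzoyl]oxy}-2-hydroxy-6-(2-oxoheptyl)benzoate | CCCCCC(=O)Cc1cc(OC(=O)c2c(OCc3ccccc3)cc(OCc3ccccc3)cc2CC(=O)CCCCC)cc(O)c1C(=O)OCc1ccccc1 | intermediate
19 | 4-{[2,4-dihydroxy-6-(2-oxoheptyl)benzoyl]oxy}-2-hydroxy-6-(2-oxoheptyl)benzoic acid | CCCCCC(=O)Cc1cc(OC(=O)c2c(O)cc(O)cc2CC(=O)CCCCC)cc(O)c1C(=O)O | target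

**Step count**

Total: 10 steps. Longest linear sequence: 10 steps (hexanal through 13, 15, 17 and 18 to 19; resorcylate 13 serves both as the ring A phenol and as the source of the ring B acid).

**Steps most likely to fail**

Step 5. The β-alkyl ynoate may add so slowly that thermal decay and silyl transfer of the acyclic diene outrun the cycloaddition, leaving low conversion. The fallback sets out from 9 and comes back at 13. Dimedone would be silylated (TMSCl, Et3N) to 5,5-dimethyl-3-(trimethylsilyloxy)cyclohex-2-en-1-one F1 and then (LiN(iPr)2, TMSCl, THF, −78 °C) to 5,5-dimethyl-1,3-bis(trimethylsilyloxy)cyclohexa-1,3-diene F2, a cyclic diene that tolerates 140–160 °C. Heated neat with 9, it should give the bicyclic adduct benzyl 8,8-dimethyl-3-[(2-pentyl-1,3-dioxolan-2-yl)methyl]-1,5-bis(trimethylsilyloxy)bicyclo[2.2.2]octa-2,5-diene-2-carboxylate F3 with the same regiochemistry. This adduct loses 2-methylpropene by retro-Diels–Alder fragmentation (Alder–Rickert) to give benzyl 6-[(2-pentyl-1,3-dioxolan-2-yl)methyl]-2,4-bis(trimethylsilyloxy)benzoate F4. Methanolysis (K2CO3, MeOH) then gives 13.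

Step 8. Acylation by the hindered acid chloride may be slow, and attack of the neighbouring ketal oxygen on the acyl chloride or acylation at the C2 hydroxyl may compete. The fallback sets out from 6 and 13 and comes back at 19; it builds ring B on the ester instead of coupling a preformed hindered acid. Compound 6 would be lithiated (n-BuLi) and carboxylated with CO2 to 4-(2-pentyl-1,3-dioxolan-2-yl)but-2-ynoic acid F5. This unhindered acid would be joined at once to the C4 hydroxyl of 13 by Steglich esterification (DCC, catalytic DMAP, CH2Cl2, 0 °C) to give benzyl 2-hydroxy-6-[(2-pentyl-1,3-dioxolan-2-yl)methyl]-4-{[4-(2-pentyl-1,3-dioxolan-2-yl)but-2-ynoyl]oxy}benzoate F6. A second cycloaddition with 10 under the conditions of step 5, on what is now a more electron-poor aryl ynoate, should give benzyl 4-({2,4-dihydroxy-6-[(2-pentyl-1,3-dioxolan-2-yl)methyl]benzoyl}oxy)-2-hydroxy-6-[(2-pentyl-1,3-dioxolan-2-yl)methyl]benzoate F7. Ketal hydrolysis as in step 9 would give benzyl 4-{[2,4-dihydroxy-6-(2-oxoheptyl)benzoyl]oxy}-2-hydroxy-6-(2-oxoheptyl)benzoate F8, and hydrogenolysis as in step 10 would give 19.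

Step 7. Hydroxide attack at the doubly ortho-substituted ester carbonyl may be too slow, and prolonged heating may erode the benzyl ethers. The fallback sets out from 6 and comes back at 15; it uses an ester that is cleaved at the allyl group and not at the carbonyl. Compound 6 would be lithiated and acylated with allyl chloroformate to prop-2-en-1-yl 4-(2-pentyl-1,3-dioxolan-2-yl)but-2-ynoate F9. Cycloaddition with 10 as in step 5 would give prop-2-en-1-yl 2,4-dihydroxy-6-[(2-pentyl-1,3-dioxolan-2-yl)methyl]benzoate F10. Benzylation (BnBr, K2CO3, DMF) would give prop-2-en-1-yl 2,4-bis(benzyloxy)-6-[(2-pentyl-1,3-dioxolan-2-yl)methyl]benzoate F11. Tsuji–Trost deallylation (Pd(PPh3)4 cat., morpholine, THF, rt) would then release 15.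

**Further compounds**

F1 | step 5 | 5,5-dimethyl-3-(trimethylsilyloxy)cyclohex-2-en-1-one | CC1(C)CC(=O)C=C(O[Si](C)(C)C)C1
F2 | step 5 | 5,5-dimethyl-1,3-bis(trimethylsilyloxy)cyclohexa-1,3-diene | CC1(C)CC(O[Si](C)(C)C)=CC(O[Si](C)(C)C)=C1
F3 | step 5 | benzyl 8,8-dimethyl-3-[(2-pentyl-1,3-dioxolan-2-yl)methyl]-1,5-bis(trimethylsilyloxy)bicyclo[2.2.2]octa-2,5-diene-2-carboxylate (racemic) | C[Si](C)(C)OC12CC(C)(C)C(C(O[Si](C)(C)C)=C1)C(CC1(CCCCC)OCCO1)=C2C(=O)OCc1ccccc1
F4 | step 5 | benzyl 6-[(2-pentyl-1,3-dioxolan-2-yl)methyl]-2,4-bis(trimethylsilyloxy)benzoate | O=C(OCc1ccccc1)c1c(O[Si](C)(C)C)cc(O[Si](C)(C)C)cc1CC1(CCCCC)OCCO1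
F5 | step 8 | 4-(2-pentyl-1,3-dioxolan-2-yl)but-2-ynoic acid | CCCCCC1(CC#CC(=O)O)OCCO1
F6 | step 8 | benzyl 2-hydroxy-6-[(2-pentyl-1,3-dioxolan-2-yl)methyl]-4-{[4-(2-pentyl-1,3-dioxolan-2-yl)but-2-ynoyl]oxy}benzoate | O=C(OCc1ccccc1)c1c(O)cc(OC(=O)C#CCC2(CCCCC)OCCO2)cc1CC1(CCCCC)OCCO1
F7 | step 8 | benzyl 4-({2,4-dihydroxy-6-[(2-pentyl-1,3-dioxolan-2-yl)methyl]benzoyl}oxy)-2-hydroxy-6-[(2-pentyl-1,3-dioxolan-2-yl)methyl]benzoate | O=C(OCc1ccccc1)c1c(O)cc(OC(=O)c2c(O)cc(O)cc2CC2(CCCCC)OCCO2)cc1CC1(CCCCC)OCCO1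
F8 | step 8 | benzyl 4-{[2,4-dihydroxy-6-(2-oxoheptyl)benzoyl]oxy}-2-hydroxy-6-(2-oxoheptyl)benzoate | CCCCCC(=O)Cc1cc(OC(=O)c2c(O)cc(O)cc2CC(=O)CCCCC)cc(O)c1C(=O)OCc1ccccc1
F9 | step 7 | prop-2-en-1-yl 4-(2-pentyl-1,3-dioxolan-2-yl)but-2-ynoate | CCCCCC1(CC#CC(=O)OCC=C)OCCO1
F10 | step 7 | prop-2-en-1-yl 2,4-dihydroxy-6-[(2-pentyl-1,3-dioxolan-2-yl)methyl]benzoate | C=CCOC(=O)c1c(O)cc(O)cc1CC1(CCCCC)OCCO1
F11 | step 7 | prop-2-en-1-yl 2,4-bis(benzyloxy)-6-[(2-pentyl-1,3-dioxolan-2-yl)methyl]benzoate | C=CCOC(=O)c1c(OCc2ccccc2)cc(OCc2ccccc2)cc1CC1(CCCCC)OCCO1
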